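Numbering: C7 is the carbinol carbon, C8 the oxolane methine that bears it, C8' the neighbouring ring methine, and C7' the benzylic CH2 on C8'. The target is (7S,8S,8'R), with the C8 and C8' substituents cis.
Cuts: C7–aryl and C7–OH are undone together, since both come from one boron-mediated event on an O-acylated C7 methylene. C7'–aryl is cut next, leaving cis-3,4-bis(hydroxymethyl)oxolane and a single protected bromophenol that supplies both aryl groups.
Enabling feature: C7 is an exocyclic secondary benzylic carbinol flanked only by an aryl ring and the ring methine C8. At the CH2–O(acyl) level it offers two diastereotopic α-oxygen hydrogens to a chiral base, and neither C8 nor C8' ever sits beside a carbonyl group, so the less stable cis pair stays intact.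
Forward: the only ring, the oxolane, is bought as a furan and saturated. One arm is capped as the hindered benzoate and the other is joined to the first aryl group by Negishi coupling. The second aryl group and the hydroxyl go onto C7 by lithiation–borylation–oxidation, and desilylation ends the route.
Stereochemistry: cis C8/C8' comes from syn hydrogenation, the absolute sense from lipase desymmetrisation of the meso diol, and C7 from (+)-sparteine.

Key step: step 10

Assumption: the lipase is taken to acetylate the arm that gives the (3R,4R)-monoacetate; because either arm can become C7, the antipode serves equally well once the order of arm elaboration is exchanged (fallback to step 3).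
Abbreviations: TIB = 2,4,6-triisopropylbenzoyl, TIPS = triisopropylsilyl, pin = pinacolato, SPhos = 2-dicyclohexylphosphino-2',6'-dimethoxybiphenyl, DIAD = diisopropyl azodicarboxylate.

Step 1
Reactants: 1 diethyl furan-3,4-dicarboxylate
Product: 2 diethyl cis-oxolane-3,4-dicarboxylate (meso; 3R,4S)
Conditions: H2 (50 bar), 5% Rh/C, EtOH, 50 °C
Reagents that add atoms: none
Why: Heterogeneous catalytic hydrogenation delivers hydrogen to the adsorbed face of the furan (syn addition), so both ester groups should end up on the same side of the new oxolane and the product is the achiral cis diester.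

Step 2
Reactants: 2 diethyl cis-oxolane-3,4-dicarboxylate
Product: 3 cis-oxolane-3,4-diyldimethanol (meso; 3R,4S)
Conditions: LiAlH4, THF, 0 °C to rt; Na2SO4·10H2O quench
Reagents that add atoms: none
Why: Hydride reduction of the esters with LiAlH4 is much faster than their enolisation at this temperature, so the cis relationship should pass unchanged into the meso 1,4-diol.

Step 3
Reactants: 3 cis-oxolane-3,4-diyldimethanol
Product: 4 [(3R,4R)-4-(hydroxymethyl)oxolan-3-yl]methyl acetate (cis)
Conditions: Burkholderia cepacia lipase (immobilised), vinyl acetate, t-BuOMe/THF, 25 °C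
Reagents that add atoms: vinyl acetate, C=COC(C)=O
Why: Irreversible lipase-catalysed transesterification (enzymatic desymmetrisation of a meso diol) acylates one of the two enantiotopic CH2OH arms and thereby fixes the absolute configuration of both ring methines in one operation.

Step 4
Reactants: 4 [(3R,4R)-4-(hydroxymethyl)oxolan-3-yl]methyl acetate; 5 2,4,6-triisopropylbenzoic acid
Product: 6 [(3S,4R)-4-(acetoxymethyl)oxolan-3-yl]methyl 2,4,6-triisopropylbenzoate
Conditions: PPh3, DIAD, THF, 0 °C to rt
Reagents that add atoms: none
Why: Mitsunobu esterification is the standard way to attach this very hindered acid to a primary alcohol, and its near-neutral medium should not provoke acetyl migration between the arms or touch either stereocentre.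

Step 5
Reactants: 6 [(3S,4R)-4-(acetoxymethyl)oxolan-3-yl]methyl 2,4,6-triisopropylbenzoate
Product: 7 [(3S,4S)-4-(hydroxymethyl)oxolan-3-yl]methyl 2,4,6-triisopropylbenzoate
Conditions: K2CO3 (0.2 equiv), MeOH, 0 °C to rt
Reagents that add atoms: none
Why: Base-catalysed transesterification with methanol removes the unhindered acetate, whereas the benzoate carbonyl is shielded by its two ortho isopropyl groups and should stay intact.

Step 6
Reactants: 7 [(3S,4S)-4-(hydroxymethyl)oxolan-3-yl]methyl 2,4,6-triisopropylbenzoate
Product: 8 [(3S,4R)-4-(iodomethyl)oxolan-3-yl]methyl 2,4,6-triisopropylbenzoate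
Conditions: I2, PPh3, imidazole, CH2Cl2, 0 °C to rt
Reagents that add atoms: iodine, II
Why: Appel-type iodination proceeds through an alkoxyphosphonium ion that iodide displaces at the primary CH2 only, so both ring methines keep their configuration.

Step 7
Reactants: 9 5-bromo-2-methoxyphenol
Product: 10 (5-bromo-2-methoxyphenoxy)triisopropylsilane
Conditions: TIPSCl, imidazole, DMF, rt
Reagents that add atoms: chlorotriisopropylsilane, CC(C)[Si](Cl)(C(C)C)C(C)C
Why: Imidazole-promoted O-silylation gives a bulky aryl silyl ether that has no acidic benzylic C–H, screens its ortho positions against later lithiation and falls off with fluoride at the end.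

Step 8
Reactants: 8 [(3S,4R)-4-(iodomethyl)oxolan-3-yl]methyl 2,4,6-triisopropylbenzoate; 10 (5-bromo-2-methoxyphenoxy)triisopropylsilane
Product: 12 [(3S,4R)-4-{[4-methoxy-3-(triisopropylsilyloxy)phenyl]methyl}oxolan-3-yl]methyl 2,4,6-triisopropylbenzoate, via alkylzinc iodide 11 (not isolated)
Conditions: Zn dust, LiCl, THF, 40 °C; then 10, Pd(OAc)2 (2 mol %), SPhos (4 mol %), THF, 25 to 50 °C
Reagents that add atoms: none
Why: LiCl-assisted zinc insertion into the primary iodide followed by Negishi coupling is well established for β-branched, γ-oxygenated alkylzinc iodides, the bulky biarylphosphine speeds reductive elimination past β-hydride elimination, and C8' takes no part in the bond change.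

Step 9
Reactants: 10 (5-bromo-2-methoxyphenoxy)triisopropylsilane
Product: 13 2-[4-methoxy-3-(triisopropylsilyloxy)phenyl]-4,4,5,5-tetramethyl-1,3,2-dioxaborolane
Conditions: B2pin2, PdCl2(dppf) (3 mol %), KOAc, 1,4-dioxane, 90 °C
Reagents that add atoms: bis(pinacolato)diboron, CC1(C)OB(OC1(C)C)B1OC(C)(C)C(C)(C)O1
Why: Miyaura borylation of an aryl bromide under the weak base KOAc tolerates the aryl silyl ether and gives the pinacol boronate without homocoupling of the product.

Step 10
Reactants: 12 [(3S,4R)-4-{[4-methoxy-3-(triisopropylsilyloxy)phenyl]methyl}oxolan-3-yl]methyl 2,4,6-triisopropylbenzoate; 13 2-[4-methoxy-3-(triisopropylsilyloxy)phenyl]-4,4,5,5-tetramethyl-1,3,2-dioxaborolane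
Product: 17 (7S,8S,8'R)-bis(triisopropylsilyl) ether of the target, via (7R)-7-lithio benzoate 14 (not isolated), via lithium boronate complex 15 (not isolated), via (7S)-benzylic pinacol boronic ester 16 (not isolated)
Conditions: s-BuLi (1.2 equiv), (+)-sparteine (1.2 equiv), Et2O, −78 °C, 5 h; 13 (1.5 equiv), Et2O, −78 °C, 2 h, then 35 °C, 12 h; then THF, 2 M NaOH, 30% H2O2, 0 °C
Reagents that add atoms: hydrogen peroxide, OO
Why: The carbonyl oxygen of the hindered benzoate docks s-BuLi·(+)-sparteine, which removes the pro-R hydrogen at C7 to give the configurationally stable (7R)-organolithium 14; boronate 13 captures it with retention to give 15, on warming the aryl group shifts from boron to C7 antiperiplanar to the departing carboxylate (inversion at C7) to give 16, and alkaline H2O2 exchanges boron for hydroxyl with retention. This is the known lithiation–borylation of primary alkyl 2,4,6-triisopropylbenzoates with aryl pinacol boronates, a reagent-controlled Matteson-type homologation, followed by boronate oxidation. No ring is closed; the bonds made are C7–aryl and C7–O. The one new stereocentre, C7, is set by the diamine: with the priority order OH > aryl > C8 the (−)-enantiomer would lead through the (S)-carbanion to the (7R)-carbinol, so (+)-sparteine is used for (7S) and is expected to override the bias of the adjacent C8. The step needs site-selective deprotonation at C7, which is secured by the proximity of the base to the ester carbonyl, by the absence of benzylic ether C–H bonds and by the silyl groups that screen the neighbouring ring positions, while C8 and C8' carry no acidifying group and cannot epimerise. Selective migration is secured because the aryl group is the only carbon ligand on boron and the carboxylate leaves readily, so pinacol oxygen migration should not compete.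

Step 11
Reactants: 17 (7S,8S,8'R)-bis(triisopropylsilyl) ether of the target
Product: 18 (S)-[(3S,4R)-4-(3-hydroxy-4-methoxybenzyl)oxolan-3-yl](3-hydroxy-4-methoxyphenyl)methanol (target)
Conditions: Bu4NF (2.5 equiv), AcOH (2.5 equiv), THF, 0 °C
Reagents that add atoms: none
Why: Fluoride-mediated desilylation cleaves both aryl silyl ethers, and the acetic acid buffer protonates the phenoxides yet is too weak to ionise the p-methoxybenzylic carbinol, so C7 should keep its configuration.

Compound list
1 | diethyl furan-3,4-dicarboxylate | CCOC(=O)c1cocc1C(=O)OCC | starting material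
2 | diethyl cis-oxolane-3,4-dicarboxylate (meso; 3R,4S) | CCOC(=O)[C@H]1COC[C@H]1C(=O)OCC | intermediate
3 | cis-oxolane-3,4-diyldimethanol (meso; 3R,4S) | OC[C@H]1COC[C@H]1CO | intermediate
4 | [(3R,4R)-4-(hydroxymethyl)oxolan-3-yl]methyl acetate | CC(=O)OC[C@H]1COC[C@H]1CO | intermediate
5 | 2,4,6-triisopropylbenzoic acid | CC(C)c1cc(C(C)C)c(C(=O)O)c(C(C)C)c1 | starting material
6 | [(3S,4R)-4-(acetoxymethyl)oxolan-3-yl]methyl 2,4,6-triisopropylbenzoate | CC(=O)OC[C@H]1COC[C@H]1COC(=O)c1c(C(C)C)cc(C(C)C)cc1C(C)C | intermediate
7 | [(3S,4S)-4-(hydroxymethyl)oxolan-3-yl]methyl 2,4,6-triisopropylbenzoate | OC[C@H]1COC[C@H]1COC(=O)c1c(C(C)C)cc(C(C)C)cc1C(C)C | intermediate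
8 | [(3S,4R)-4-(iodomethyl)oxolan-3-yl]methyl 2,4,6-triisopropylbenzoate | IC[C@H]1COC[C@H]1COC(=O)c1c(C(C)C)cc(C(C)C)cc1C(C)C | intermediate
9 | 5-bromo-2-methoxyphenol | COc1ccc(Br)cc1O | starting material
10 | (5-bromo-2-methoxyphenoxy)triisopropylsilane | COc1ccc(Br)cc1O[Si](C(C)C)(C(C)C)C(C)C | intermediate
11 | alkylzinc iodide from 8 (C–I replaced by C–ZnI, cis ring centres unchanged) | I[Zn]C[C@H]1COC[C@H]1COC(=O)c1c(C(C)C)cc(C(C)C)cc1C(C)C | intermediate
12 | [(3S,4R)-4-{[4-methoxy-3-(triisopropylsilyloxy)phenyl]methyl}oxolan-3-yl]methyl 2,4,6-triisopropylbenzoate | COc1ccc(C[C@H]2COC[C@H]2COC(=O)c2c(C(C)C)cc(C(C)C)cc2C(C)C)cc1O[Si](C(C)C)(C(C)C)C(C)C | intermediate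
13 | 2-[4-methoxy-3-(triisopropylsilyloxy)phenyl]-4,4,5,5-tetramethyl-1,3,2-dioxaborolane | COc1ccc(B2OC(C)(C)C(C)(C)O2)cc1O[Si](C(C)C)(C(C)C)C(C)C | intermediate
14 | (7R)-7-lithio derivative of 12 (lithium held by the ester carbonyl and (+)-sparteine) | COc1ccc(C[C@H]2COC[C@H]2[C@@H]([Li])OC(=O)c2c(C(C)C)cc(C(C)C)cc2C(C)C)cc1O[Si](C(C)C)(C(C)C)C(C)C | intermediate
15 | lithium (7R)-boronate complex (boron bears C7, the aryl group and pinacol; C7 still bears the benzoate) | [Li+].COc1ccc(C[C@H]2COC[C@H]2[C@@H]([B-]3(OC(C)(C)C(C)(C)O3)c3ccc(OC)c(O[Si](C(C)C)(C(C)C)C(C)C)c3)OC(=O)c3c(C(C)C)cc(C(C)C)cc3C(C)C)cc1O[Si](C(C)C)(C(C)C)C(C)C | intermediate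
16 | (7S)-secondary benzylic pinacol boronic ester (C7 bears Bpin, the aryl group and H) | COc1ccc(C[C@H]2COC[C@H]2[C@H](B2OC(C)(C)C(C)(C)O2)c2ccc(OC)c(O[Si](C(C)C)(C(C)C)C(C)C)c2)cc1O[Si](C(C)C)(C(C)C)C(C)C | intermediate
17 | (S)-[(3S,4R)-4-{[4-methoxy-3-(triisopropylsilyloxy)phenyl]methyl}oxolan-3-yl][4-methoxy-3-(triisopropylsilyloxy)phenyl]methanol | COc1ccc(C[C@H]2COC[C@H]2[C@H](O)c2ccc(OC)c(O[Si](C(C)C)(C(C)C)C(C)C)c2)cc1O[Si](C(C)C)(C(C)C)C(C)C | intermediate
18 | (S)-[(3S,4R)-4-(3-hydroxy-4-methoxybenzyl)oxolan-3-yl](3-hydroxy-4-methoxyphenyl)methanol, CNP0108210.1 | COc1ccc(C[C@H]2COC[C@H]2[C@H](O)c2ccc(OC)c(O)c2)cc1O | target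

Total step count: 11
Longest linear sequence: 9 steps (1, 2, 3, 4, 5, 6, 8, 10, 11); steps 7 and 9 form the aryl branch.

Steps most likely to fail

Step 10.
- What may go wrong: deprotonation at the β-branched, ring-flanked C7 may be slow or poorly face-selective, because the ring oxygen can compete with the diamine for lithium.
- What may go wrong: lithiation ortho to a methoxy group may intrude. In either case a C7 epimer mixture or regioisomers would be carried straight into the boronate.
- Fallback: the stereodefining deprotonation is separated from the C–C bond formation. Setting out from 12, the carbanion made with s-BuLi/(+)-sparteine is quenched with Me3SnCl (retention) to give the (7R)-α-trimethylstannyl benzoate F1. This compound is isolable, so the C7 epimer and any ring-stannylated material can be removed by chromatography.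
- Rejoining the route: tin–lithium exchange with n-BuLi in Et2O at −78 °C (retention, no diamine needed) regenerates 14 as a single epimer. The route is rejoined at 14, followed by addition of 13, migration and oxidation to 17.

Step 3.
- What may go wrong: acetyl transfer may go to the other enantiotopic arm, or acetyl migration between the arms may erode the enantiomeric purity.
- Fallback: the two arms are elaborated in the opposite order, so the route no longer depends on which arm the enzyme prefers. Setting out from 3, the lipase then delivers the (3S,4S)-monoacetate F2.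
- Its free arm is iodinated (I2, PPh3, imidazole) to give the iodomethyl acetate F3.
- Zinc insertion (Zn, LiCl, THF) gives the alkylzinc iodide F4.
- Negishi coupling with 10 (Pd(OAc)2, SPhos) gives the arylmethyl acetate F5.
- Diisobutylaluminium hydride in CH2Cl2 at −78 °C takes off the acetate without exposing the aryl silyl ether to base and gives the primary alcohol F6.
- Rejoining the route: Mitsunobu esterification of F6 with 5 returns to the route at 12.

Step 8.
- What may go wrong: zinc insertion may be sluggish, the zinc reagent may be protonated, or β-hydride elimination from the β-branched alkylpalladium intermediate may divert material to reduced or alkene products.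
- Fallback: the polarity of the coupling is reversed and the metal changed. Setting out from 10, bromine–lithium exchange (n-BuLi, THF, −78 °C) gives the aryllithium F7, and ZnCl2 converts it into the arylzinc chloride F8.
- Rejoining the route: F8 is coupled with iodide 8 under Ni(acac)2 (10 mol %) and 4-(trifluoromethyl)styrene in THF/N-methylpyrrolidone at −15 °C. This is a nickel-catalysed aryl–alkyl Negishi coupling established for primary alkyl iodides that carry esters. It returns to the route at 12.

Further compounds
F1 | step 10 | (7R)-7-(trimethylstannyl) derivative of 12 | COc1ccc(C[C@H]2COC[C@H]2[C@@H]([Sn](C)(C)C)OC(=O)c2c(C(C)C)cc(C(C)C)cc2C(C)C)cc1O[Si](C(C)C)(C(C)C)C(C)C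
F2 | step 3 | [(3S,4S)-4-(hydroxymethyl)oxolan-3-yl]methyl acetate | OC[C@H]1COC[C@H]1COC(C)=O
F3 | step 3 | [(3S,4R)-4-(iodomethyl)oxolan-3-yl]methyl acetate | IC[C@H]1COC[C@H]1COC(C)=O
F4 | step 3 | alkylzinc iodide from F3 (cis ring centres unchanged) | I[Zn]C[C@H]1COC[C@H]1COC(C)=O
F5 | step 3 | [(3S,4R)-4-{[4-methoxy-3-(triisopropylsilyloxy)phenyl]methyl}oxolan-3-yl]methyl acetate | COc1ccc(C[C@H]2COC[C@H]2COC(C)=O)cc1O[Si](C(C)C)(C(C)C)C(C)C
F6 | step 3 | [(3R,4R)-4-{[4-methoxy-3-(triisopropylsilyloxy)phenyl]methyl}oxolan-3-yl]methanol | COc1ccc(C[C@H]2COC[C@H]2CO)cc1O[Si](C(C)C)(C(C)C)C(C)C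
F7 | step 8 | [4-methoxy-3-(triisopropylsilyloxy)phenyl]lithium | COc1ccc([Li])cc1O[Si](C(C)C)(C(C)C)C(C)C
F8 | step 8 | [4-methoxy-3-(triisopropylsilyloxy)phenyl]zinc chloride | COc1ccc([Zn]Cl)cc1O[Si](C(C)C)(C(C)C)C(C)C
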